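**Retrosynthetic overview**
1. Vibsanin E ⇐ (E)-alkenyl boronate + 3-methylbut-2-enoic acid (stereoretentive C–O coupling); the boronate ⇐ C11 aldehyde; the acetonyl group at C10 ⇐ enolate alkylation.
2. Tricyclic core ⇐ key step: a hydrogen-atom-transfer-initiated radical 7-endo conjugate addition that forms the C1–C11 bond, making the quaternary centre C1, the stereocentre C11 and the seven-membered ring in one operation.
3. Its precursor, a cis-fused dihydropyran/methylenecyclohexane carrying an (E)-enone ⇐ Wittig methylenation and aldol condensation of a bicyclic diketone ⇐ oxa-Michael/Michael annulation of (R)-4-(2-hydroxypropan-2-yl)cyclohex-2-enone with but-3-yn-2-one.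
4. That enone ⇐ Saegusa oxidation, MeMgBr addition and a catalytic asymmetric Diels–Alder reaction of a 2-silyloxybutadiene with methyl acrylate.
5. Ring order: cyclohexane (Diels–Alder) → pyran (annulation) → cycloheptanone (radical cyclisation).

Locants for tricyclic compounds are those of 6-oxatricyclo[6.3.2.0^{4,13}]tridecane: C1 quaternary methyl carbon, C4 and C13 cyclohexane–pyran fusion, C7 the OCH2 carbon, C8 between C7 and the ketone C9, C10 and C11 the two side-chain-bearing carbons.

Assumption: the (S)-oxazaborolidine–AlBr3 catalyst is taken to give the (R)-ester in step 2; if the sense proves opposite, the (R)-catalyst is used.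

**Route**

Step 1
Reactants: 1 but-3-en-2-one
Product: 2 2-[(triisopropylsilyl)oxy]buta-1,3-diene
Conditions: TIPSOTf, Et3N, CH2Cl2, 0 °C to rt
Reagents that add atoms: triisopropylsilyl trifluoromethanesulfonate, CC(C)[Si](OS(=O)(=O)C(F)(F)F)(C(C)C)C(C)C
Why: Soft enolisation and O-silylation of the enone (silyl dienol ether formation) gives the 2-silyloxy diene; no stereocentre is formed.

Step 2
Reactants: 2 2-[(triisopropylsilyl)oxy]buta-1,3-diene; 3 methyl acrylate
Product: 4 methyl (R)-4-[(triisopropylsilyl)oxy]cyclohex-3-ene-1-carboxylate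
Conditions: (S)-3,3-diphenyl-1-(o-tolyl)tetrahydro-1H,3H-pyrrolo[1,2-c][1,3,2]oxazaborole (10 mol %), AlBr3 (8 mol %), CH2Cl2, −78 to −40 °C
Reagents that add atoms: none
Why: Catalytic enantioselective Diels–Alder reaction (Corey oxazaborolidine–AlBr3 Lewis acid); the 2-silyloxy group gives the "para" adduct and the chiral Lewis acid shields one face of the bound acrylate, setting the ester-bearing carbon (later C4) as R.

Step 3
Reactants: 4 methyl (R)-4-[(triisopropylsilyl)oxy]cyclohex-3-ene-1-carboxylate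
Product: 5 (R)-2-{4-[(triisopropylsilyl)oxy]cyclohex-3-en-1-yl}propan-2-ol
Conditions: MeMgBr (3 equiv), THF, 0 °C to rt; aq. NH4Cl
Reagents that add atoms: methylmagnesium bromide, C[Mg]Br
Why: Double Grignard addition to the ester gives the tertiary alcohol; the silyl enol ether is inert and the stereocentre is not touched.

Step 4
Reactants: 5 (R)-2-{4-[(triisopropylsilyl)oxy]cyclohex-3-en-1-yl}propan-2-ol
Product: 6 (R)-4-(2-hydroxypropan-2-yl)cyclohex-2-en-1-one
Conditions: Pd(OAc)2 (10 mol %), O2 (1 atm), DMSO, 50 °C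
Reagents that add atoms: none
Why: Saegusa–Ito oxidation; palladation at the enol ether α-carbon and β-hydride elimination can only place the new C=C next to the substituted carbon, giving the 4-substituted enone under neutral conditions that do not racemise the γ-stereocentre.

Step 5
Reactants: 6 (R)-4-(2-hydroxypropan-2-yl)cyclohex-2-en-1-one; 7 but-3-yn-2-one
Product: 9 (4aS,8aR)-4-acetyl-1,1-dimethyl-4a,5,8,8a-tetrahydro-1H-isochromen-6(7H)-one, via oxa-Michael adduct 8 (not isolated)
Conditions: PMe3 (20 mol %), CH2Cl2, 0 °C to rt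
Reagents that add atoms: none
Why: Phosphine-catalysed tandem oxa-Michael/Michael (Rauhut–Currier-type) annulation: the tertiary alcohol adds to the ynone and the resulting phosphonium enolate attacks the enone β-carbon; the attack must be axial and comes from the tether on the neighbouring carbon, so the new ring fusion is cis (4aS).

Step 6
Reactants: 9 (4aS,8aR)-4-acetyl-1,1-dimethyl-4a,5,8,8a-tetrahydro-1H-isochromen-6(7H)-one
Product: 10 1-[(4aS,8aR)-1,1-dimethyl-6-methylidene-4a,5,6,7,8,8a-hexahydro-1H-isochromen-4-yl]ethan-1-one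
Conditions: Ph3PCH3Br, KOt-Bu, THF, 0 °C to rt
Reagents that add atoms: methyltriphenylphosphonium bromide, C[P+](c1ccccc1)(c1ccccc1)c1ccccc1.[Br-]
Why: Wittig methylenation is selective for the saturated cyclohexanone over the deactivated vinylogous-ester ketone; the new CH2 becomes the C1 methyl group in step 8.

Step 7
Reactants: 10 1-[(4aS,8aR)-1,1-dimethyl-6-methylidene-4a,5,6,7,8,8a-hexahydro-1H-isochromen-4-yl]ethan-1-one; 11 2,2-dimethoxyacetaldehyde (60 wt % in water)
Product: 13 (E)-4,4-dimethoxy-1-[(4aS,8aR)-1,1-dimethyl-6-methylidene-4a,5,6,7,8,8a-hexahydro-1H-isochromen-4-yl]but-2-en-1-one, via aldol adduct 12 (not isolated)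
Conditions: K2CO3, MeOH/H2O, 40 °C
Reagents that add atoms: none
Why: Claisen–Schmidt aldol condensation of the only enolisable position (the acetyl CH3) with a non-enolisable aldehyde; E1cB dehydration gives the (E)-enone.

Step 8
Reactants: 13 (E)-4,4-dimethoxy-1-[(4aS,8aR)-1,1-dimethyl-6-methylidene-4a,5,6,7,8,8a-hexahydro-1H-isochromen-4-yl]but-2-en-1-one
Product: 14 (1S,4R,11S,13S)-11-(dimethoxymethyl)-1,5,5-trimethyl-6-oxatricyclo[6.3.2.0^{4,13}]tridec-7-en-9-one
Conditions: Fe(acac)3 (30 mol %), PhSiH3 (3 equiv), MeOH/THF 1:1, 0.01 M, 50 °C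
Reagents that add atoms: none
Why: Metal-hydride hydrogen-atom transfer to the 1,1-disubstituted alkene followed by intramolecular Giese addition (Baran reductive olefin coupling, here in an untested 7-endo bridging mode): the hydrogen atom creates the C1 methyl group, the tertiary C1 radical can reach the enone only through an axial bond cis to the axial C13–C8 bond (C1 = S), the (E)-enone passes under the one-carbon bridge with the acetal group outward and H11 inward (C11 = S), and the α-keto radical is reduced to the iron enolate and protonated.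

Step 9
Reactants: 14 (1S,4R,11S,13S)-11-(dimethoxymethyl)-1,5,5-trimethyl-6-oxatricyclo[6.3.2.0^{4,13}]tridec-7-en-9-one
Product: 15 (1S,4R,8S,11S,13S)-11-(dimethoxymethyl)-1,5,5-trimethyl-6-oxatricyclo[6.3.2.0^{4,13}]tridecan-9-one
Conditions: H2 (1 atm), Pd/C (10 wt %), EtOAc, rt
Reagents that add atoms: none
Why: Heterogeneous syn-hydrogenation of the enol-ether C=C from the exposed convex face (the face of H13) gives H8 cis to H13 (8S) and turns the vinylogous ester into the tetrahydropyran; ketone and acetal are inert.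

Step 10
Reactants: 15 (1S,4R,8S,11S,13S)-11-(dimethoxymethyl)-1,5,5-trimethyl-6-oxatricyclo[6.3.2.0^{4,13}]tridecan-9-one; 16 3-bromo-2-methoxyprop-1-ene
Product: 18 (1S,4R,8S,10S,11S,13S)-1,5,5-trimethyl-9-oxo-10-(2-oxopropyl)-6-oxatricyclo[6.3.2.0^{4,13}]tridecane-11-carbaldehyde, via C10-allylated enol ether 17 (not isolated)
Conditions: LDA, THF, −78 °C; 16, DMPU, −78 to −30 °C; then 1 M HCl, THF, 0 °C to rt
Reagents that add atoms: water, O
Why: Kinetic enolate alkylation: LDA removes the less hindered C10–H rather than the ring-fusion C8–H, the allylic bromide enters anti to the C11 substituent (10S, trans), and aqueous acid then hydrolyses the enol ether to the methyl ketone and the acetal to the aldehyde.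

Step 11
Reactants: 18 (1S,4R,8S,10S,11S,13S)-1,5,5-trimethyl-9-oxo-10-(2-oxopropyl)-6-oxatricyclo[6.3.2.0^{4,13}]tridecane-11-carbaldehyde
Product: 19 (1S,4R,8S,10S,11S,13S)-1,5,5-trimethyl-10-(2-oxopropyl)-11-[(E)-2-(4,4,5,5-tetramethyl-1,3,2-dioxaborolan-2-yl)ethenyl]-6-oxatricyclo[6.3.2.0^{4,13}]tridecan-9-one
Conditions: CrCl2 (8 equiv), Cl2CHBpin (2 equiv), LiI (4 equiv), THF, 25 °C
Reagents that add atoms: 2-(dichloromethyl)-4,4,5,5-tetramethyl-1,3,2-dioxaborolane, ClC(Cl)B1OC(C)(C)C(C)(C)O1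
Why: Takai–Utimoto boryl olefination with the geminal dichromium reagent is selective for the aldehyde over both ketones, adds the last side-chain carbon and gives the (E)-alkenyl boronate.

Step 12
Reactants: 19 (1S,4R,8S,10S,11S,13S)-1,5,5-trimethyl-10-(2-oxopropyl)-11-[(E)-2-(4,4,5,5-tetramethyl-1,3,2-dioxaborolan-2-yl)ethenyl]-6-oxatricyclo[6.3.2.0^{4,13}]tridecan-9-one; 20 3-methylbut-2-enoic acid
Product: 21 vibsanin E, (E)-2-[(1S,4R,8S,10S,11S,13S)-1,5,5-trimethyl-9-oxo-10-(2-oxopropyl)-6-oxatricyclo[6.3.2.0^{4,13}]tridecan-11-yl]ethenyl 3-methylbut-2-enoate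
Conditions: Cu(OTf)2 (20 mol %), DMAP (40 mol %), 4 Å molecular sieves, O2 (1 atm), MeCN, 40 °C
Reagents that add atoms: none
Why: Chan–Lam-type oxidative copper-catalysed C–O coupling of the alkenyl boronate with the carboxylic acid proceeds with retention at the alkene, so the E geometry from step 11 is carried into the enol ester without base strong enough to open the β-alkoxy ketone.

**Compound list**
1 | but-3-en-2-one | CC(=O)C=C | starting material
2 | 2-[(triisopropylsilyl)oxy]buta-1,3-diene | C=CC(=C)O[Si](C(C)C)(C(C)C)C(C)C | intermediate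
3 | methyl acrylate | COC(=O)C=C | starting material
4 | methyl (R)-4-[(triisopropylsilyl)oxy]cyclohex-3-ene-1-carboxylate | COC(=O)[C@H]1CC=C(O[Si](C(C)C)(C(C)C)C(C)C)CC1 | intermediate
5 | (R)-2-{4-[(triisopropylsilyl)oxy]cyclohex-3-en-1-yl}propan-2-ol | CC(C)(O)[C@H]1CC=C(O[Si](C(C)C)(C(C)C)C(C)C)CC1 | intermediate
6 | (R)-4-(2-hydroxypropan-2-yl)cyclohex-2-en-1-one | CC(C)(O)[C@@H]1CCC(=O)C=C1 | intermediate
7 | but-3-yn-2-one | CC(=O)C#C | starting material
8 | (R,E)-4-{[2-(4-oxocyclohex-2-en-1-yl)propan-2-yl]oxy}but-3-en-2-one | CC(=O)/C=C/OC(C)(C)[C@@H]1CCC(=O)C=C1 | intermediate (not isolated)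
9 | (4aS,8aR)-4-acetyl-1,1-dimethyl-4a,5,8,8a-tetrahydro-1H-isochromen-6(7H)-one (cis-fused) | CC(=O)C1=COC(C)(C)[C@@H]2CCC(=O)C[C@@H]21 | intermediate
10 | 1-[(4aS,8aR)-1,1-dimethyl-6-methylidene-4a,5,6,7,8,8a-hexahydro-1H-isochromen-4-yl]ethan-1-one | CC(=O)C1=COC(C)(C)[C@@H]2CCC(=C)C[C@@H]21 | intermediate
11 | 2,2-dimethoxyacetaldehyde | COC(OC)C=O | starting material
12 | 3-hydroxy-4,4-dimethoxy-1-[(4aS,8aR)-1,1-dimethyl-6-methylidene-4a,5,6,7,8,8a-hexahydro-1H-isochromen-4-yl]butan-1-one (both C3 epimers) | COC(OC)C(O)CC(=O)C1=COC(C)(C)[C@@H]2CCC(=C)C[C@@H]21 | intermediate (not isolated)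
13 | (E)-4,4-dimethoxy-1-[(4aS,8aR)-1,1-dimethyl-6-methylidene-4a,5,6,7,8,8a-hexahydro-1H-isochromen-4-yl]but-2-en-1-one | COC(OC)/C=C/C(=O)C1=COC(C)(C)[C@@H]2CCC(=C)C[C@@H]21 | intermediate
14 | (1S,4R,11S,13S)-11-(dimethoxymethyl)-1,5,5-trimethyl-6-oxatricyclo[6.3.2.0^{4,13}]tridec-7-en-9-one | C1C(=O)C2=COC(C)(C)[C@@H]3CC[C@@](C)(C[C@@H]32)[C@H]1C(OC)OC | intermediate
15 | (1S,4R,8S,11S,13S)-11-(dimethoxymethyl)-1,5,5-trimethyl-6-oxatricyclo[6.3.2.0^{4,13}]tridecan-9-one | C1C(=O)[C@@H]2COC(C)(C)[C@@H]3CC[C@@](C)(C[C@@H]32)[C@H]1C(OC)OC | intermediate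
16 | 3-bromo-2-methoxyprop-1-ene (2-methoxyallyl bromide) | COC(=C)CBr | starting material
17 | (1S,4R,8S,10S,11S,13S)-11-(dimethoxymethyl)-10-(2-methoxyprop-2-en-1-yl)-1,5,5-trimethyl-6-oxatricyclo[6.3.2.0^{4,13}]tridecan-9-one | COC(=C)C[C@@H]1C(=O)[C@@H]2COC(C)(C)[C@@H]3CC[C@@](C)(C[C@@H]32)[C@H]1C(OC)OC | intermediate (not isolated)
18 | (1S,4R,8S,10S,11S,13S)-1,5,5-trimethyl-9-oxo-10-(2-oxopropyl)-6-oxatricyclo[6.3.2.0^{4,13}]tridecane-11-carbaldehyde | CC(=O)C[C@@H]1C(=O)[C@@H]2COC(C)(C)[C@@H]3CC[C@@](C)(C[C@@H]32)[C@H]1C=O | intermediate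
19 | (1S,4R,8S,10S,11S,13S)-1,5,5-trimethyl-10-(2-oxopropyl)-11-[(E)-2-(4,4,5,5-tetramethyl-1,3,2-dioxaborolan-2-yl)ethenyl]-6-oxatricyclo[6.3.2.0^{4,13}]tridecan-9-one | CC(=O)C[C@@H]1C(=O)[C@@H]2COC(C)(C)[C@@H]3CC[C@@](C)(C[C@@H]32)[C@H]1/C=C/B4OC(C)(C)C(C)(C)O4 | intermediate
20 | 3-methylbut-2-enoic acid | CC(C)=CC(=O)O | starting material
21 | vibsanin E | CC(=O)C[C@@H]1C(=O)[C@@H]2COC(C)(C)[C@@H]3CC[C@@](C)(C[C@@H]32)[C@H]1/C=C/OC(=O)C=C(C)C | target

**Totals**
Total step count: 12. Longest linear sequence: 12 steps (from 1; all other building blocks are commercial).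

**Three steps most likely to fail**

Step 8 (radical 7-endo cyclisation). The likely failure is reduction or isomerisation of the alkene before the slow ring closure. The fallback makes the same tertiary radical with no hydride source present and sets out from 13. Mukaiyama hydration (Co(acac)2, O2, PhSiH3, then Me2S) gives the tertiary alcohol (E)-1-[(4aS,8aR)-6-hydroxy-1,1,6-trimethyl-4a,5,6,7,8,8a-hexahydro-1H-isochromen-4-yl]-4,4-dimethoxybut-2-en-1-one F1. Titanium-mediated dehydroxylative radical generation (Cp*TiCl3 10 mol %, Zn, Et3SiCl, THF) then releases the C1 radical from the C–O bond; it cyclises onto the enone and the titanium enolate is protonated on work-up. The route is rejoined at 14.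

Step 5 (oxa-Michael/Michael annulation). The likely failure is that the alkoxide generated next to the γ-acidic enone racemises or fragments it, or that the adduct stops at 8. The fallback forms the C–O bond before the enone exists and sets out from 5. PMe3-catalysed addition of 5 to 7 gives (R,E)-4-({2-[4-(triisopropylsilyloxy)cyclohex-3-en-1-yl]propan-2-yl}oxy)but-3-en-2-one F2. Saegusa–Ito oxidation (Pd(OAc)2, O2, DMSO) gives 8, now isolated. The ring is then closed under Lewis acid instead of nucleophilic catalysis (Sc(OTf)3 10 mol %, CH2Cl2, −40 °C): the enol-ether carbon of the vinylogous ester attacks the activated enone and a proton is lost. The route is rejoined at 9.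

Step 12 (C–O coupling of the alkenyl boronate). The likely failure is sluggish transmetalation of the pinacol boronate or protodeboronation. The fallback reverses the polarity of the alkenyl partner and sets out from 18. Takai iodo-olefination (CHI3, CrCl2, THF) gives (1S,4R,8S,10S,11R,13S)-11-[(E)-2-iodoethenyl]-1,5,5-trimethyl-10-(2-oxopropyl)-6-oxatricyclo[6.3.2.0^{4,13}]tridecan-9-one F3. Ullmann-type vinylation of the carboxylate of 20 (CuI, N,N′-dimethylethylenediamine, Cs2CO3, toluene, 60 °C) then forms the enol ester with retention. The route is rejoined at 21.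

**Further compounds**
F1 | step 8 | (E)-1-[(4aS,8aR)-6-hydroxy-1,1,6-trimethyl-4a,5,6,7,8,8a-hexahydro-1H-isochromen-4-yl]-4,4-dimethoxybut-2-en-1-one (C6 epimers) | COC(OC)/C=C/C(=O)C1=COC(C)(C)[C@@H]2CCC(C)(O)C[C@@H]21
F2 | step 5 | (R,E)-4-({2-[4-(triisopropylsilyloxy)cyclohex-3-en-1-yl]propan-2-yl}oxy)but-3-en-2-one | CC(=O)/C=C/OC(C)(C)[C@H]1CC=C(O[Si](C(C)C)(C(C)C)C(C)C)CC1
F3 | step 12 | (1S,4R,8S,10S,11R,13S)-11-[(E)-2-iodoethenyl]-1,5,5-trimethyl-10-(2-oxopropyl)-6-oxatricyclo[6.3.2.0^{4,13}]tridecan-9-one | CC(=O)C[C@@H]1C(=O)[C@@H]2COC(C)(C)[C@@H]3CC[C@@](C)(C[C@@H]32)[C@H]1/C=C/I
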